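Retrosynthesis: the quinone is unmasked last from a 2,3,4-trimethoxy-6-alkylphenol. Before that the exocyclic N–C bond to the dehydrohydantoin (1-methylparabanic acid), the imidazole bonds N1–C2 and N3–C4 (α-methylamino ketone + cyanamide) and the imidazole C4–CH2Ar bond (N-methoxy-N-methylamide + 4-methoxybenzyl Grignard) are cut, leaving an N-Boc-N-methyl arylalanine amide.
Its benzene ring, the future quinone (numbering: C1/C4 carbonyls, C2/C3 methoxy, C5 alkyl, C6 H), is cut at C3–C4 and C5–C6 into a four-carbon diene C6–C1–C2–C3 and a two-carbon alkyne C4–C5. The alkyne comes from propargylation of the sarcosine amide enolate, which makes the bond between the future imidazole C-5 and its CH2.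
Feature that allows this: C1, C2 and C3 carry oxygen on three neighbouring carbons beside the only ring C–H (C6), which is the pattern of the bis(silyl) dienol ether of methyl 2-methoxyacetoacetate. C4 (oxygen) and C5 (CH2 branch) map onto an alk-2-ynal whose formyl group on C4 is exchanged for oxygen afterwards by Baeyer–Villiger oxidation.
Forward order: diene (steps 1–2); ynal on the amino acid chain (steps 3–5); benzene ring by Diels–Alder reaction and aromatisation (step 6); O-methylation and formyl-to-hydroxyl exchange (steps 7–8); ketone (step 9); imidazole ring (step 10); dehydrohydantoin (steps 11–12); quinone (step 13).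
Stereochemistry: the target has no stereocentre; the single centre made in step 4 is carried as a racemate and becomes sp2 (imidazole C-5) in step 10.

Key step: step 6

Remark: the dehydrohydantoin unit is taken in the tautomer of the given SMILES (exocyclic N–H, endocyclic C=N).

Step 1
Reactants: 1 methyl methoxyacetate; 2 N-methoxy-N-methylacetamide
Product: 3 methyl 2-methoxy-3-oxobutanoate (racemic)
Conditions: LiN(i-Pr)2 (1.1 equiv), THF, –78 °C; then 2, –78 → 0 °C; 1 M HCl quench
Reagents that add atoms: none
Why: Crossed Claisen condensation in which the lithium enolate of 1 is C-acetylated by the N-methoxy-N-methylamide 2, whose chelated tetrahedral adduct should prevent a second addition and release the β-keto ester on acidic work-up.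

Step 2
Reactants: 3 methyl 2-methoxy-3-oxobutanoate
Product: 5 1,2-dimethoxy-1,3-bis(trimethylsilyloxy)buta-1,3-diene (E/Z mixture; used crude), via silyl enol ether 4 (not isolated)
Conditions: Me3SiCl (1.2 equiv), Et3N, hexane, rt; filter, concentrate; then LiN(i-Pr)2 (1.1 equiv), THF, –78 °C; Me3SiCl; filter under argon, concentrate
Reagents that add atoms: chlorotrimethylsilane, C[Si](C)(C)Cl
Why: The standard two-stage silylation of a β-keto ester (O-silylation of the ketone enol, then γ-deprotonation and O-silylation of the ester dienolate) should give the 1-alkoxy-1,3-bis(silyloxy)diene.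

Step 3
Reactants: 6 N-(tert-butoxycarbonyl)-N-methylglycine (Boc-sarcosine)
Product: 7 tert-butyl N-{2-[methoxy(methyl)amino]-2-oxoethyl}-N-methylcarbamate
Conditions: 1,1'-carbonyldiimidazole (1.1 equiv), CH2Cl2, 0 °C → rt; then MeNH(OMe)·HCl (1.2 equiv), rt
Reagents that add atoms: N,O-dimethylhydroxylamine hydrochloride, CNOC.Cl
Why: Amide coupling through the acyl imidazolide is a routine way to make N-methoxy-N-methylamides (Weinreb amides) of N-protected amino acids.

Step 4
Reactants: 7 tert-butyl N-{2-[methoxy(methyl)amino]-2-oxoethyl}-N-methylcarbamate; 8 3-bromoprop-1-yne (propargyl bromide)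
Product: 9 tert-butyl N-{1-[methoxy(methyl)amino]-1-oxopent-4-yn-2-yl}-N-methylcarbamate (racemic)
Conditions: LiN(i-Pr)2 (1.1 equiv), THF, –78 °C; 8 (1.3 equiv), –78 → –30 °C
Reagents that add atoms: none
Why: Amide enolate alkylation (SN2) with a reactive propargylic halide; the new stereocentre is made as a racemate on purpose because it later becomes the sp2 carbon C-5 of the imidazole.

Step 5
Reactants: 9 tert-butyl N-{1-[methoxy(methyl)amino]-1-oxopent-4-yn-2-yl}-N-methylcarbamate
Product: 10 tert-butyl N-{1-[methoxy(methyl)amino]-1,6-dioxohex-4-yn-2-yl}-N-methylcarbamate (racemic ynal)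
Conditions: LiN(i-Pr)2 (1.05 equiv), THF, –78 °C; DMF (4 equiv), –78 → –20 °C; inverse quench into cold 10% aq. KH2PO4/MTBE
Reagents that add atoms: N,N-dimethylformamide, CN(C)C=O
Why: Formylation of a lithium acetylide with DMF should give the alk-2-ynal, since the sp C–H is by far the most acidic site and the buffered inverse quench keeps the liberated dimethylamine from adding to the product.

Step 6
Reactants: 10 tert-butyl N-{1-[methoxy(methyl)amino]-1,6-dioxohex-4-yn-2-yl}-N-methylcarbamate; 5 1,2-dimethoxy-1,3-bis(trimethylsilyloxy)buta-1,3-diene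
Product: 12 tert-butyl N-{3-(2-formyl-3,5-dihydroxy-4-methoxyphenyl)-1-[methoxy(methyl)amino]-1-oxopropan-2-yl}-N-methylcarbamate (racemic), via cyclohexadiene adduct 11 (not isolated)
Conditions: 5 (2 equiv), toluene, 80 °C, argon; then THF/10% aq. citric acid, rt
Reagents that add atoms: none
Why: Diels–Alder reaction of an electron-rich 1,3-bis(silyloxy)diene with an alk-2-ynal followed by aromatisation, a known route from such dienes and acetylenic carbonyl compounds to salicylaldehyde- and resorcylate-type arenes. The cycloaddition is concerted but strongly asynchronous: the CH2 terminus of 5 (its most nucleophilic carbon, activated by both silyloxy groups) bonds to the β-alkynyl carbon of 10 and the ketene-acetal carbon bonds to the formyl-bearing carbon, which closes the six-membered carbocycle in a [4+2] mode with both σ-bonds made across the diene termini. Adduct 11 should then lose methanol from the ketene-acetal carbon and the ring CH2 (1,4-elimination), and the silyl ethers are hydrolysed, so the ring arrives aromatic with the formyl group ortho to one hydroxyl and para to the other. No new stereocentre survives, because the one sp3 ketal carbon of 11 is flattened on aromatisation and the side-chain centre stays racemic. The step needs regioselectivity and C≡C over C=O chemoselectivity; the first is secured by the matched polarisation of diene and ynal, the second by running the reaction thermally without a Lewis acid, so that hetero-Diels–Alder or aldol addition at the aldehyde is not expected to compete.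

Step 7
Reactants: 12 tert-butyl N-{3-(2-formyl-3,5-dihydroxy-4-methoxyphenyl)-1-[methoxy(methyl)amino]-1-oxopropan-2-yl}-N-methylcarbamate
Product: 13 tert-butyl N-{3-(2-formyl-3,4,5-trimethoxyphenyl)-1-[methoxy(methyl)amino]-1-oxopropan-2-yl}-N-methylcarbamate (racemic)
Conditions: MeI (5 equiv), K2CO3 (4 equiv), DMF, 40 °C
Reagents that add atoms: iodomethane, CI
Why: Williamson O-methylation of both phenols (the chelated ortho-hydroxyl needs the excess and gentle warming), while the amide and carbamate have no N–H and cannot be alkylated.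

Step 8
Reactants: 13 tert-butyl N-{3-(2-formyl-3,4,5-trimethoxyphenyl)-1-[methoxy(methyl)amino]-1-oxopropan-2-yl}-N-methylcarbamate
Product: 15 tert-butyl N-{3-(2-hydroxy-3,4,5-trimethoxyphenyl)-1-[methoxy(methyl)amino]-1-oxopropan-2-yl}-N-methylcarbamate (racemic), via aryl formate 14 (not isolated)
Conditions: mCPBA (1.5 equiv), CH2Cl2, 0 °C → rt; then K2CO3 (0.3 equiv), MeOH, 0 °C
Reagents that add atoms: 3-chloroperoxybenzoic acid, OOC(=O)c1cccc(Cl)c1
Why: Baeyer–Villiger (Dakin-type) oxidation of an electron-rich benzaldehyde, in which the trimethoxyaryl group migrates, followed by methanolysis of the formate, should replace the formyl carbon by the phenolic oxygen that becomes the C-4 carbonyl oxygen of the quinone.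

Step 9
Reactants: 15 tert-butyl N-{3-(2-hydroxy-3,4,5-trimethoxyphenyl)-1-[methoxy(methyl)amino]-1-oxopropan-2-yl}-N-methylcarbamate; 16 (4-methoxybenzyl)magnesium chloride
Product: 17 tert-butyl N-[1-(2-hydroxy-3,4,5-trimethoxyphenyl)-4-(4-methoxyphenyl)-3-oxobutan-2-yl]-N-methylcarbamate (racemic)
Conditions: 16 (3.2 equiv, 0.25 M in THF), THF, –20 → 0 °C; sat. aq. NH4Cl
Reagents that add atoms: none
Why: Ketone synthesis from an N-methoxy-N-methylamide and a Grignard reagent; one equivalent is spent on the phenol and the chelated tetrahedral magnesium adduct should stop the addition at the ketone stage.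

Step 10
Reactants: 17 tert-butyl N-[1-(2-hydroxy-3,4,5-trimethoxyphenyl)-4-(4-methoxyphenyl)-3-oxobutan-2-yl]-N-methylcarbamate; 18 cyanamide
Product: 20 6-({2-amino-4-[(4-methoxyphenyl)methyl]-1-methyl-1H-imidazol-5-yl}methyl)-2,3,4-trimethoxyphenol, via amino ketone hydrochloride 19 (not isolated)
Conditions: 4 M HCl in 1,4-dioxane, 0 °C → rt; evaporate; then 18 (6 equiv), degassed H2O/EtOH, pH 4.5 (1 M NaOH), 95 °C, argon; 1 M NaOH to pH 10
Reagents that add atoms: none
Why: Acidolysis of the tert-butyl carbamate and condensation of the α-(methylamino) ketone salt with cyanamide (guanylation of the secondary amine, then cyclodehydration onto the ketone) is the classical 2-aminoimidazole synthesis and places N-methyl next to the carbon bearing the trimethoxyphenol-methyl group.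

Step 11
Reactants: 21 N-methylurea; 22 oxalyl chloride
Product: 23 1-methylimidazolidine-2,4,5-trione (1-methylparabanic acid)
Conditions: THF, 0 °C → reflux
Reagents that add atoms: none
Why: Double N-acylation of a urea by oxalyl chloride is the standard preparation of parabanic acids.

Step 12
Reactants: 20 6-({2-amino-4-[(4-methoxyphenyl)methyl]-1-methyl-1H-imidazol-5-yl}methyl)-2,3,4-trimethoxyphenol; 23 1-methylimidazolidine-2,4,5-trione
Product: 24 5-({5-[(2-hydroxy-3,4,5-trimethoxyphenyl)methyl]-4-[(4-methoxyphenyl)methyl]-1-methyl-1H-imidazol-2-yl}amino)-3-methyl-2H-imidazole-2,4(3H)-dione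
Conditions: 23 (2 equiv), N,O-bis(trimethylsilyl)acetamide (4 equiv), MeCN, rt; then 20, toluene, 110 °C; MeOH, rt
Reagents that add atoms: none
Why: Condensation of a 2-aminoimidazole with O-silylated 1-methylparabanic acid (addition–elimination at the silyl imidate carbon C-4, next to the unsubstituted nitrogen) is the established way to the dehydrohydantoin unit of the naamidines; the transiently silylated phenol is freed by the methanol treatment.

Step 13
Reactants: 24 5-({5-[(2-hydroxy-3,4,5-trimethoxyphenyl)methyl]-4-[(4-methoxyphenyl)methyl]-1-methyl-1H-imidazol-2-yl}amino)-3-methyl-2H-imidazole-2,4(3H)-dione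
Product: 25 naamidine F
Conditions: PhI(OAc)2 (1.1 equiv), MeCN/H2O (2:1), 0 °C
Reagents that add atoms: water, O
Why: Oxidative demethylation of a 4-methoxyphenol with a hypervalent iodine reagent (water attacks the methoxy-bearing para carbon of the phenoxonium intermediate and methanol is lost) should give the 2,3-dimethoxy-1,4-benzoquinone at 0 °C, where the anisyl ring and the acylated aminoimidazole are expected to survive.

Compound list
1 | methyl methoxyacetate | COCC(=O)OC | starting material
2 | N-methoxy-N-methylacetamide | CC(=O)N(C)OC | starting material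
3 | methyl 2-methoxy-3-oxobutanoate (racemic) | CC(=O)C(OC)C(=O)OC | intermediate
4 | methyl 2-methoxy-3-(trimethylsilyloxy)but-2-enoate | CC(O[Si](C)(C)C)=C(OC)C(=O)OC | intermediate
5 | 1,2-dimethoxy-1,3-bis(trimethylsilyloxy)buta-1,3-diene (E/Z mixture) | C=C(O[Si](C)(C)C)C(OC)=C(OC)O[Si](C)(C)C | intermediate
6 | N-(tert-butoxycarbonyl)-N-methylglycine (Boc-sarcosine) | CN(CC(=O)O)C(=O)OC(C)(C)C | starting material
7 | tert-butyl N-{2-[methoxy(methyl)amino]-2-oxoethyl}-N-methylcarbamate | CON(C)C(=O)CN(C)C(=O)OC(C)(C)C | intermediate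
8 | 3-bromoprop-1-yne (propargyl bromide) | BrCC#C | starting material
9 | tert-butyl N-{1-[methoxy(methyl)amino]-1-oxopent-4-yn-2-yl}-N-methylcarbamate (racemic) | CON(C)C(=O)C(CC#C)N(C)C(=O)OC(C)(C)C | intermediate
10 | tert-butyl N-{1-[methoxy(methyl)amino]-1,6-dioxohex-4-yn-2-yl}-N-methylcarbamate (racemic) | CON(C)C(=O)C(CC#CC=O)N(C)C(=O)OC(C)(C)C | intermediate
11 | tert-butyl N-{3-[2-formyl-3,4-dimethoxy-3,5-bis(trimethylsilyloxy)cyclohexa-1,4-dien-1-yl]-1-[methoxy(methyl)amino]-1-oxopropan-2-yl}-N-methylcarbamate (diastereomer mixture) | COC1(O[Si](C)(C)C)C(C=O)=C(CC(N(C)C(=O)OC(C)(C)C)C(=O)N(C)OC)CC(O[Si](C)(C)C)=C1OC | intermediate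
12 | tert-butyl N-{3-(2-formyl-3,5-dihydroxy-4-methoxyphenyl)-1-[methoxy(methyl)amino]-1-oxopropan-2-yl}-N-methylcarbamate (racemic) | O=Cc1c(O)c(OC)c(O)cc1CC(N(C)C(=O)OC(C)(C)C)C(=O)N(C)OC | intermediate
13 | tert-butyl N-{3-(2-formyl-3,4,5-trimethoxyphenyl)-1-[methoxy(methyl)amino]-1-oxopropan-2-yl}-N-methylcarbamate (racemic) | O=Cc1c(OC)c(OC)c(OC)cc1CC(N(C)C(=O)OC(C)(C)C)C(=O)N(C)OC | intermediate
14 | 6-{2-[(tert-butoxycarbonyl)(methyl)amino]-3-[methoxy(methyl)amino]-3-oxopropyl}-2,3,4-trimethoxyphenyl formate (racemic) | O=COc1c(OC)c(OC)c(OC)cc1CC(N(C)C(=O)OC(C)(C)C)C(=O)N(C)OC | intermediate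
15 | tert-butyl N-{3-(2-hydroxy-3,4,5-trimethoxyphenyl)-1-[methoxy(methyl)amino]-1-oxopropan-2-yl}-N-methylcarbamate (racemic) | Oc1c(OC)c(OC)c(OC)cc1CC(N(C)C(=O)OC(C)(C)C)C(=O)N(C)OC | intermediate
16 | (4-methoxybenzyl)magnesium chloride | COc1ccc(C[Mg]Cl)cc1 | starting material
17 | tert-butyl N-[1-(2-hydroxy-3,4,5-trimethoxyphenyl)-4-(4-methoxyphenyl)-3-oxobutan-2-yl]-N-methylcarbamate (racemic) | COc1ccc(CC(=O)C(Cc2cc(OC)c(OC)c(OC)c2O)N(C)C(=O)OC(C)(C)C)cc1 | intermediate
18 | cyanamide | NC#N | starting material
19 | 4-(2-hydroxy-3,4,5-trimethoxyphenyl)-1-(4-methoxyphenyl)-3-(methylamino)butan-2-one hydrochloride (racemic) | CNC(Cc1cc(OC)c(OC)c(OC)c1O)C(=O)Cc1ccc(OC)cc1.Cl | intermediate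
20 | 6-({2-amino-4-[(4-methoxyphenyl)methyl]-1-methyl-1H-imidazol-5-yl}methyl)-2,3,4-trimethoxyphenol | COc1ccc(Cc2nc(N)n(C)c2Cc2cc(OC)c(OC)c(OC)c2O)cc1 | intermediate
21 | N-methylurea | CNC(N)=O | starting material
22 | oxalyl chloride | ClC(=O)C(Cl)=O | starting material
23 | 1-methylimidazolidine-2,4,5-trione (1-methylparabanic acid) | CN1C(=O)NC(=O)C1=O | intermediate
24 | 5-({5-[(2-hydroxy-3,4,5-trimethoxyphenyl)methyl]-4-[(4-methoxyphenyl)methyl]-1-methyl-1H-imidazol-2-yl}amino)-3-methyl-2H-imidazole-2,4(3H)-dione | COc1ccc(Cc2nc(NC3=NC(=O)N(C)C3=O)n(C)c2Cc2cc(OC)c(OC)c(OC)c2O)cc1 | intermediate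
25 | naamidine F | COC1=C(OC)C(=O)C(Cc2c(Cc3ccc(OC)cc3)nc(NC3=NC(=O)N(C)C3=O)n2C)=CC1=O | target

Total step count: 13.
Longest linear sequence: 10 steps (steps 3, 4, 5, 6, 7, 8, 9, 10, 12, 13, from Boc-sarcosine).

Steps most likely to fail

Step 6. The propargylic ynal may isomerise to the allenal or oligomerise on heating faster than it is intercepted by the fully substituted ketene-acetal terminus of the diene, and silyl transfer or addition at the formyl group may divert the diene. The fallback buys the benzene ring instead of building it. It sets out from 7: the lithium enolate (LiN(i-Pr)2, THF, –78 °C) is alkylated with commercial 5-(bromomethyl)-1,2,3-trimethoxybenzene to give tert-butyl N-{1-[methoxy(methyl)amino]-1-oxo-3-(3,4,5-trimethoxyphenyl)propan-2-yl}-N-methylcarbamate F1. Bromination with N-bromosuccinimide (MeCN, 0 °C) at the one free type of ring position, ortho to the benzylic carbon, gives the 2-bromo-3,4,5-trimethoxyphenyl compound F2. Miyaura borylation (bis(pinacolato)diboron, Pd(dppf)Cl2, KOAc, 1,4-dioxane, 90 °C) gives the aryl pinacol boronate F3, which is oxidised without isolation (NaBO3·4H2O, THF/H2O, rt) to the phenol. The fallback comes back to the route at 15.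

Step 13. Oxidation of the electron-rich acylated aminoimidazole or of the 4-methoxybenzyl ring may compete with oxidation of the phenol, and the fresh quinone may take up nucleophiles from the medium. The fallback inverts the order of the last two events so that the heterocycle is protected by protonation during the oxidation. It sets out from 20: oxidative demethylation with (NH4)2Ce(NO3)6 (2.2 equiv) in MeCN/H2O containing CF3CO2H at 0 °C gives 5-({2-amino-4-[(4-methoxyphenyl)methyl]-1-methyl-1H-imidazol-5-yl}methyl)-2,3-dimethoxy-1,4-benzoquinone F4, kept as its salt until use. Condensation with 23 under the silylating conditions of step 12 then closes the route at 25.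

Step 10. In hot aqueous acid the ortho-phenol may close reversibly onto the ketone (2-hydroxychromane, then 4H-chromene), and the amino ketone may self-condense, both faster than guanylation by cyanamide. The fallback installs the guanidine in protected form under mild, non-aqueous conditions. It sets out from 17: after the same HCl removal of the carbamate, the amine salt 19 is guanylated with N,N'-bis(tert-butoxycarbonyl)-N''-triflylguanidine and Et3N in CH2Cl2 at rt to give di-tert-butyl N,N'-({[1-(2-hydroxy-3,4,5-trimethoxyphenyl)-4-(4-methoxyphenyl)-3-oxobutan-2-yl](methyl)amino}methylylidene)biscarbamate F5. Treatment with CF3CO2H in CH2Cl2 at rt removes both carbamates, and the free guanidine should cyclise onto the ketone with loss of water. After basic work-up the fallback comes back to the route at 20.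

Further compounds
F1 | step 6 | tert-butyl N-{1-[methoxy(methyl)amino]-1-oxo-3-(3,4,5-trimethoxyphenyl)propan-2-yl}-N-methylcarbamate (racemic) | CON(C)C(=O)C(Cc1cc(OC)c(OC)c(OC)c1)N(C)C(=O)OC(C)(C)C
F2 | step 6 | tert-butyl N-{3-(2-bromo-3,4,5-trimethoxyphenyl)-1-[methoxy(methyl)amino]-1-oxopropan-2-yl}-N-methylcarbamate (racemic) | CON(C)C(=O)C(Cc1cc(OC)c(OC)c(OC)c1Br)N(C)C(=O)OC(C)(C)C
F3 | step 6 | tert-butyl N-{1-[methoxy(methyl)amino]-1-oxo-3-[3,4,5-trimethoxy-2-(4,4,5,5-tetramethyl-1,3,2-dioxaborolan-2-yl)phenyl]propan-2-yl}-N-methylcarbamate (racemic) | CON(C)C(=O)C(Cc1cc(OC)c(OC)c(OC)c1B1OC(C)(C)C(C)(C)O1)N(C)C(=O)OC(C)(C)C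
F4 | step 13 | 5-({2-amino-4-[(4-methoxyphenyl)methyl]-1-methyl-1H-imidazol-5-yl}methyl)-2,3-dimethoxy-1,4-benzoquinone | COC1=C(OC)C(=O)C(Cc2c(Cc3ccc(OC)cc3)nc(N)n2C)=CC1=O
F5 | step 10 | di-tert-butyl N,N'-({[1-(2-hydroxy-3,4,5-trimethoxyphenyl)-4-(4-methoxyphenyl)-3-oxobutan-2-yl](methyl)amino}methylylidene)biscarbamate (racemic) | COc1ccc(CC(=O)C(Cc2cc(OC)c(OC)c(OC)c2O)N(C)C(NC(=O)OC(C)(C)C)=NC(=O)OC(C)(C)C)cc1
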